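(All runs are calculated for an exercise; noise was put on by code.)

Without rate constants, you read the flask through one ratio: x, isomer of the product per target, and c, its climb per hour, taken from Saturday's run between its first and last readings. This makes x a clock, and the share of target is simply 1/(1+x).

| setting | Wednesday's | Thursday's | Saturday's | flask |
|---|---|---|---|---|
| starting material | 26 mM | 26 mM | 26 mM | 26 mM |
| partner | 16 mM | 23 mM | 31.2 mM | 31.2 mM |
| protic impurity | 1.3 mM | 1.3 mM | 2 mM | 1.30 mM |
| remark | run made earlier | run made earlier | run made earlier |  |
| time |  |  |  | 2.0 h |

- Wednesday's (time / min: target / %, isomer of the product / %): 25.0: 35.2, 2.8; 50.0: 36.8, 5.0; 80.0: 37.5, 5.9; 90.0: 36.3, 4.7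
- Thursday's (time / min: target / %, isomer of the product / %): 12.0: 40.1, 3.5; 30.0: 47.1, 5.4; 60.0: 49.1, 5.3; 90.0: 48.7, 7.6
- Saturday's (time / min: target / %, isomer of the product / %): 8.00: 42.1, 3.5; 20.0: 52.0, 5.0; 40.0: 56.2, 5.9; 90.0: 56.2, 8.9

(each reading ± 0.5 percentage points)



- share of target in target plus isomer of the product at 15 s
- share of target in target plus isomer of the product at 2.0 h
- which of target and isomer of the product there is more of at 2.0 h

Saturday's x goes from 0.0831 at 8.00 min to 0.158 at 90.0 min, so c is 0.0550 h⁻¹. Your flask has Saturday's partner but less protic impurity, so is the clock valid for it? Thursday's run has the flask's impurity and less partner, yet its x at 90.0 min is also 0.156. Wednesday's last reading gives 0.129, which looks like an objection, but its reading at 80.0 min gives 0.157, and each reading carries a scatter of 0.5 percentage points. You keep the clock.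

Running it back to 15 s gives x of 0.0760, a share of 92.9%; the inverse of this early x is only your estimate of the selectivity factor, drawn from two scattered readings. Running it forward to 2.0 h gives 0.186, a share of 84.3%, with target ahead.

But the line may bend. Saturday's late chord from 40.0 min gives 0.0641 h⁻¹, which shows no flattening. Even so, holding x at its last reading gives 86.4%, so the doubt spans 2 points.

The forecast gives 92.8% and 84.5%, with target ahead, on the ground that “the isomer keeps creeping up at about 0.05–0.07 %/min while target stays flat”.

The flask gives 92.0% and 85.3%, with 57.0% target against 9.79% isomer of the product.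

    starting material + partner ⇌ target (K = 300 M⁻¹, k = 0.0860 M⁻¹ s⁻¹)
    starting material ⇌ dormant form (K = 1.10, k = 0.00140 s⁻¹)
    starting material + partner ⇌ isomer of the product (K = 79.0 M⁻¹, k = 0.00750 M⁻¹ s⁻¹)
    starting material + protic impurity → quenched substrate (k = 0.600 M⁻¹ s⁻¹)

In this flask the relaxation half-life of the target step, both directions together at 2.00 h, is 0.108 h, shorter than the 2.0 h of the run, and x stands at 0.172 against the 0.186 of your line with c. The neighbour flask with 120 mM of partner, 4.62 equiv, has the same line value from c, and at 2.00 h it holds 76.3% target and 13.4% isomer of the product, x of 0.176 and a share of 85.1%.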